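**Retrosynthetic overview**
- The target comes from O-desilylation of its aryl TIPS ether; the E-benzylidene unit comes from dehydration (acetate, E1cB) of a β-hydroxy lactone.
- Key C–C disconnection: the exocyclic Cα–CH(OH)Ar bond, made by an intermolecular aldol between the lithium enolate of (R)-4-(3,4-dimethoxybenzyl)-γ-butyrolactone and O-TIPS-vanillin.
- The (R)-lactone comes from lactonisation of a γ-hydroxy tert-butyl ester, itself from Evans alkylation of the N-[3-(3,4-dimethoxyphenyl)propanoyl] (S)-4-benzyloxazolidinone with tert-butyl bromoacetate; this sets the only stereocentre.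
- Ring order: both benzene rings are bought; the only ring made is the γ-butyrolactone (step 5), closed before the aldol coupling.

Assumption: NaN(SiMe3)2 and LiN(i-Pr)2 are used as commercial solutions, so neither is made in the flask.

**Step 1**
Reactants: 1 3-(3,4-dimethoxyphenyl)propanoic acid; 2 (4S)-4-benzyl-1,3-oxazolidin-2-one
Product: 4 (4S)-4-benzyl-3-[3-(3,4-dimethoxyphenyl)propanoyl]-1,3-oxazolidin-2-one, via mixed pivalic anhydride 3 (not isolated)
Conditions: t-BuCOCl, Et3N, THF, −20 °C; then 2, LiCl, −20 °C → rt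
Reagents that add atoms: none
Why: Mixed-anhydride N-acylation of the oxazolidinone (LiCl/Et3N activation) is mild and high-yielding, needs no strong base and touches no stereocentre.

**Step 2**
Reactants: 4 (4S)-4-benzyl-3-[3-(3,4-dimethoxyphenyl)propanoyl]-1,3-oxazolidin-2-one; 5 tert-butyl bromoacetate
Product: 7 tert-butyl (3R)-4-[(4S)-4-benzyl-2-oxo-1,3-oxazolidin-3-yl]-3-(3,4-dimethoxybenzyl)-4-oxobutanoate, via sodium Z-enolate 6 (not isolated)
Conditions: NaN(SiMe3)2, THF, −78 °C; then 5, −78 → −40 °C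
Reagents that add atoms: none
Why: Evans asymmetric alkylation, in which the chelated sodium Z-enolate is attacked by the reactive α-bromo ester on the face anti to the auxiliary benzyl group, setting the new stereocentre as R (dr normally above 95:5, minor isomer removed by chromatography).

**Step 3**
Reactants: 7 tert-butyl (3R)-4-[(4S)-4-benzyl-2-oxo-1,3-oxazolidin-3-yl]-3-(3,4-dimethoxybenzyl)-4-oxobutanoate
Product: 9 (2R)-4-tert-butoxy-2-(3,4-dimethoxybenzyl)-4-oxobutanoic acid, via lithium peroxycarboxylate 8 (not isolated)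
Conditions: LiOH, 30% H2O2, THF/H2O, 0 °C; then aq. Na2SO3; 1 M HCl to pH 3, 0 °C
Reagents that add atoms: hydrogen peroxide, OO (one oxygen ends up in the CO2H group)
Why: Hydroperoxide-mediated imide hydrolysis (LiOOH) attacks the exocyclic carbonyl selectively, leaves the tert-butyl ester and the α-stereocentre untouched, and sulfite reduces the peracid salt to the acid while the auxiliary is recovered.

**Step 4**
Reactants: 9 (2R)-4-tert-butoxy-2-(3,4-dimethoxybenzyl)-4-oxobutanoic acid
Product: 10 tert-butyl (3R)-4-(3,4-dimethoxyphenyl)-3-(hydroxymethyl)butanoate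
Conditions: BH3·SMe2, THF, 0 °C → rt; then H2O
Reagents that add atoms: none
Why: Chemoselective borane reduction of a carboxylic acid (through its acyloxyborane) in the presence of a tert-butyl ester, under non-basic conditions that cannot epimerise the stereocentre.

**Step 5**
Reactants: 10 tert-butyl (3R)-4-(3,4-dimethoxyphenyl)-3-(hydroxymethyl)butanoate
Product: 12 (4R)-4-(3,4-dimethoxybenzyl)oxolan-2-one, via hydroxy acid 11 (not isolated)
Conditions: p-TsOH·H2O (10 mol %), toluene, 80 °C
Reagents that add atoms: none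
Why: Acid-catalysed tert-butyl ester cleavage (loss of isobutene) followed by 5-exo lactonisation closes the γ-butyrolactone, and catalytic acid in hot toluene, unlike neat TFA, keeps Friedel–Crafts tert-butylation of the veratryl ring down.

**Step 6**
Reactants: 13 vanillin (4-hydroxy-3-methoxybenzaldehyde)
Product: 14 3-methoxy-4-(triisopropylsilyloxy)benzaldehyde
Conditions: i-Pr3SiCl, imidazole, DMF, rt
Reagents that add atoms: triisopropylsilyl chloride, CC(C)[Si](Cl)(C(C)C)C(C)C
Why: Imidazole-promoted O-silylation masks the acidic phenol for the enolate step, and TIPS is chosen over TBS for its stability to amide bases and DBU.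

**Step 7**
Reactants: 12 (4R)-4-(3,4-dimethoxybenzyl)oxolan-2-one; 14 3-methoxy-4-(triisopropylsilyloxy)benzaldehyde
Product: 16 (3S,4R)-4-(3,4-dimethoxybenzyl)-3-{hydroxy[3-methoxy-4-(triisopropylsilyloxy)phenyl]methyl}oxolan-2-one, via lithium enolate 15 (not isolated)
Conditions: LiN(i-Pr)2, THF, −78 °C; then 14, −78 °C; AcOH quench at −78 °C
Reagents that add atoms: none
Why: Intermolecular aldol addition of the lactone lithium enolate to a non-enolisable aldehyde forms the key C–C bond trans to the C-4 benzyl group; the carbinol centre forms as an epimer mixture, which does not matter because both new centres are removed in step 8, and the cold acidic quench prevents retro-aldol.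

**Step 8**
Reactants: 16 (3S,4R)-4-(3,4-dimethoxybenzyl)-3-{hydroxy[3-methoxy-4-(triisopropylsilyloxy)phenyl]methyl}oxolan-2-one
Product: 18 (3E,4R)-4-(3,4-dimethoxybenzyl)-3-[3-methoxy-4-(triisopropylsilyloxy)benzylidene]oxolan-2-one, via benzylic acetate 17 (not isolated)
Conditions: Ac2O, Et3N, DMAP (cat.), CH2Cl2, 0 °C → rt; then DBU, rt
Reagents that add atoms: none
Why: Acetylation followed by DBU-mediated E1cB elimination (completing the aldol condensation) is stereoconvergent and gives the thermodynamically favoured E-benzylidene lactone (aryl away from the carbonyl oxygen) from either carbinol epimer, while C-4 is not involved.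

**Step 9**
Reactants: 18 (3E,4R)-4-(3,4-dimethoxybenzyl)-3-[3-methoxy-4-(triisopropylsilyloxy)benzylidene]oxolan-2-one
Product: 19 (3E,4R)-4-(3,4-dimethoxybenzyl)-3-(4-hydroxy-3-methoxybenzylidene)oxolan-2-one
Conditions: Bu4NF, AcOH (1:1), THF, 0 °C
Reagents that add atoms: none
Why: Fluoride-mediated desilylation of the aryl silyl ether, buffered with AcOH so that the phenoxide is protonated at once and neither E/Z scrambling nor migration of the double bond into the ring (which would destroy C-4) takes place.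

**Compound list**
1 | 3-(3,4-dimethoxyphenyl)propanoic acid | COc1ccc(CCC(=O)O)cc1OC | starting material
2 | (4S)-4-benzyl-1,3-oxazolidin-2-one | O=C1N[C@@H](Cc2ccccc2)CO1 | starting material
3 | 3-(3,4-dimethoxyphenyl)propanoic pivalic anhydride | COc1ccc(CCC(=O)OC(=O)C(C)(C)C)cc1OC | intermediate
4 | (4S)-4-benzyl-3-[3-(3,4-dimethoxyphenyl)propanoyl]-1,3-oxazolidin-2-one | COc1ccc(CCC(=O)N2[C@@H](Cc3ccccc3)COC2=O)cc1OC | intermediate
5 | tert-butyl bromoacetate | CC(C)(C)OC(=O)CBr | starting material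
6 | sodium Z-enolate of 4 | COc1ccc(C/C=C(\[O-])N2[C@@H](Cc3ccccc3)COC2=O)cc1OC.[Na+] | intermediate
7 | tert-butyl (3R)-4-[(4S)-4-benzyl-2-oxo-1,3-oxazolidin-3-yl]-3-(3,4-dimethoxybenzyl)-4-oxobutanoate | COc1ccc(C[C@H](CC(=O)OC(C)(C)C)C(=O)N2[C@@H](Cc3ccccc3)COC2=O)cc1OC | intermediate
8 | lithium (2R)-4-tert-butoxy-2-(3,4-dimethoxybenzyl)-4-oxobutaneperoxoate | COc1ccc(C[C@H](CC(=O)OC(C)(C)C)C(=O)O[O-])cc1OC.[Li+] | intermediate
9 | (2R)-4-tert-butoxy-2-(3,4-dimethoxybenzyl)-4-oxobutanoic acid | COc1ccc(C[C@H](CC(=O)OC(C)(C)C)C(=O)O)cc1OC | intermediate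
10 | tert-butyl (3R)-4-(3,4-dimethoxyphenyl)-3-(hydroxymethyl)butanoate | COc1ccc(C[C@H](CC(=O)OC(C)(C)C)CO)cc1OC | intermediate
11 | (3R)-4-(3,4-dimethoxyphenyl)-3-(hydroxymethyl)butanoic acid | COc1ccc(C[C@H](CC(=O)O)CO)cc1OC | intermediate
12 | (4R)-4-(3,4-dimethoxybenzyl)oxolan-2-one | COc1ccc(C[C@H]2COC(=O)C2)cc1OC | intermediate
13 | vanillin (4-hydroxy-3-methoxybenzaldehyde) | COc1cc(C=O)ccc1O | starting material
14 | 3-methoxy-4-(triisopropylsilyloxy)benzaldehyde | COc1cc(C=O)ccc1O[Si](C(C)C)(C(C)C)C(C)C | intermediate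
15 | lithium (4R)-4-(3,4-dimethoxybenzyl)-4,5-dihydrofuran-2-olate (lithium enolate of 12) | COc1ccc(C[C@H]2COC([O-])=C2)cc1OC.[Li+] | intermediate
16 | (3S,4R)-4-(3,4-dimethoxybenzyl)-3-{hydroxy[3-methoxy-4-(triisopropylsilyloxy)phenyl]methyl}oxolan-2-one (both carbinol epimers) | COc1ccc(C[C@H]2COC(=O)[C@@H]2C(O)c2ccc(O[Si](C(C)C)(C(C)C)C(C)C)c(OC)c2)cc1OC | intermediate
17 | [(3S,4R)-4-(3,4-dimethoxybenzyl)-2-oxooxolan-3-yl][3-methoxy-4-(triisopropylsilyloxy)phenyl]methyl acetate (both epimers) | COc1ccc(C[C@H]2COC(=O)[C@@H]2C(OC(C)=O)c2ccc(O[Si](C(C)C)(C(C)C)C(C)C)c(OC)c2)cc1OC | intermediate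
18 | (3E,4R)-4-(3,4-dimethoxybenzyl)-3-[3-methoxy-4-(triisopropylsilyloxy)benzylidene]oxolan-2-one | COc1cc(/C=C2/C(=O)OC[C@@H]2Cc2ccc(OC)c(OC)c2)ccc1O[Si](C(C)C)(C(C)C)C(C)C | intermediate
19 | (3E,4R)-4-(3,4-dimethoxybenzyl)-3-(4-hydroxy-3-methoxybenzylidene)oxolan-2-one | COc1cc(/C=C2/C(=O)OC[C@@H]2Cc2ccc(OC)c(OC)c2)ccc1O | target

**Totals**
Total step count: 9. Longest linear sequence: 8 steps (steps 1, 2, 3, 4, 5, 7, 8, 9); step 6 is a one-step side branch.

**Steps most likely to fail**

Step 2 (Evans alkylation with the bromoacetate: incomplete conversion, enolate decomposition above −40 °C, or eroded dr). The fallback sets out from 4 and comes back to the route at 12. The sodium enolate 6 is alkylated with allyl iodide instead, which is the most dependable Evans alkylation and has the same facial bias, to give (4S)-4-benzyl-3-[(2S)-2-(3,4-dimethoxybenzyl)pent-4-enoyl]-1,3-oxazolidin-2-one F1. Reductive removal of the auxiliary (LiBH4, 1 equiv H2O, Et2O, 0 °C) gives (2S)-2-(3,4-dimethoxybenzyl)pent-4-en-1-ol F2. Lemieux–Johnson cleavage of the terminal alkene (K2OsO4·2H2O cat., NaIO4, 2,6-lutidine, dioxane/H2O) gives the γ-hydroxy aldehyde in its ring-closed form, (4R)-4-(3,4-dimethoxybenzyl)oxolan-2-ol F3. Fetizon oxidation of the lactol (Ag2CO3 on Celite, toluene, reflux) then delivers lactone 12.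

Step 8 (dehydration: E/Z mixtures, or DBU-induced migration of the double bond into the ring with loss of C-4). The fallback sets out from 12 and comes back at 18, replacing the aldol/elimination pair by a Horner–Wadsworth–Emmons olefination. Lactone 12 is deprotonated with LiN(i-Pr)2 and trapped on oxygen with ClP(O)(OEt)2 to give diethyl (4R)-4-(3,4-dimethoxybenzyl)-4,5-dihydrofuran-2-yl phosphate F4. Further LiN(i-Pr)2 in the same flask induces the 1,3-phosphoryl shift from O to C, giving diethyl [(4S)-4-(3,4-dimethoxybenzyl)-2-oxooxolan-3-yl]phosphonate F5; the descriptor changes only because phosphorus raises the CIP rank of C-3, and the spatial arrangement at C-4 is that of 12. Olefination of F5 with aldehyde 14 (NaH, THF, 0 °C → rt) gives 18 directly with E geometry.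

Step 9 (fluoride desilylation: the liberated phenoxide is conjugated to the enoate and may scramble the alkene or deconjugate). The fallback sets out from 13 and comes back at 19, using an acid-labile protecting group so that the last step sees neither fluoride nor base. Vanillin 13 is protected with MeOCH2Cl/i-Pr2NEt in CH2Cl2 as 3-methoxy-4-(methoxymethoxy)benzaldehyde F6. Aldol addition of lithium enolate 15 (from 12) gives (3S,4R)-4-(3,4-dimethoxybenzyl)-3-{hydroxy[3-methoxy-4-(methoxymethoxy)phenyl]methyl}oxolan-2-one F7. Acetylation (Ac2O, Et3N, DMAP) gives the corresponding benzylic acetate F8, and DBU elimination gives (3E,4R)-4-(3,4-dimethoxybenzyl)-3-[3-methoxy-4-(methoxymethoxy)benzylidene]oxolan-2-one F9. Acetal cleavage with 2 M HCl in THF/i-PrOH at 40 °C releases 19.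

**Further compounds**
F1 | step 2 | (4S)-4-benzyl-3-[(2S)-2-(3,4-dimethoxybenzyl)pent-4-enoyl]-1,3-oxazolidin-2-one | COc1ccc(C[C@H](CC=C)C(=O)N2[C@@H](Cc3ccccc3)COC2=O)cc1OC
F2 | step 2 | (2S)-2-(3,4-dimethoxybenzyl)pent-4-en-1-ol | COc1ccc(C[C@H](CC=C)CO)cc1OC
F3 | step 2 | (4R)-4-(3,4-dimethoxybenzyl)oxolan-2-ol (anomer mixture) | COc1ccc(C[C@H]2COC(O)C2)cc1OC
F4 | step 8 | diethyl (4R)-4-(3,4-dimethoxybenzyl)-4,5-dihydrofuran-2-yl phosphate | COc1ccc(C[C@H]2COC(OP(=O)(OCC)OCC)=C2)cc1OC
F5 | step 8 | diethyl [(4S)-4-(3,4-dimethoxybenzyl)-2-oxooxolan-3-yl]phosphonate (C-3 epimers) | COc1ccc(C[C@H]2COC(=O)C2P(=O)(OCC)OCC)cc1OC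
F6 | step 9 | 3-methoxy-4-(methoxymethoxy)benzaldehyde | COCOc1ccc(C=O)cc1OC
F7 | step 9 | (3S,4R)-4-(3,4-dimethoxybenzyl)-3-{hydroxy[3-methoxy-4-(methoxymethoxy)phenyl]methyl}oxolan-2-one (both carbinol epimers) | COc1ccc(C[C@H]2COC(=O)[C@@H]2C(O)c2ccc(OCOC)c(OC)c2)cc1OC
F8 | step 9 | [(3S,4R)-4-(3,4-dimethoxybenzyl)-2-oxooxolan-3-yl][3-methoxy-4-(methoxymethoxy)phenyl]methyl acetate (both epimers) | COc1ccc(C[C@H]2COC(=O)[C@@H]2C(OC(C)=O)c2ccc(OCOC)c(OC)c2)cc1OC
F9 | step 9 | (3E,4R)-4-(3,4-dimethoxybenzyl)-3-[3-methoxy-4-(methoxymethoxy)benzylidene]oxolan-2-one | COCOc1ccc(/C=C2/C(=O)OC[C@@H]2Cc2ccc(OC)c(OC)c2)cc1OC
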